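The ester is cut at its C–O bond and the dienyl chain at C4–C5, which leaves a C13 ring ketone. Everything rests on the C1'–C6' bond of the 2,6,6-trimethylcyclohex-2-ene ring (C1' the chain-bearing CH, C2'=C3' the ring alkene, C6' the gem-dimethyl carbon): this ring is the first ring of a head-to-tail polyprenyl cyclisation stopped after one closure. An engineered squalene–hopene cyclase should turn achiral (E)-geranylacetone, an open C13 dienone with a terminal prenyl alkene and one internal trisubstituted alkene, into (S)-dihydro-alpha-ionone in one operation, setting the ring, the alkene position and the only stereocentre. A sulfone coupling and an esterification finish the route.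

Key step: step 1

Assumption: isomerically pure (5E)-geranylacetone is bought or cut from the commercial E/Z mixture by fractional distillation, and a cyclase variant carrying a base next to C3' is taken to be reachable by directed evolution of the known monocyclising variants.

Step 1
Reactants: 1 (5E)-6,10-dimethylundeca-5,9-dien-2-one ((E)-geranylacetone)
Product: 2 4-[(1S)-2,6,6-trimethylcyclohex-2-en-1-yl]butan-2-one
Conditions: evolved squalene–hopene cyclase variant (Alicyclobacillus acidocaldarius scaffold, E. coli whole cells), citrate buffer pH 6.0, 2-hydroxypropyl-β-cyclodextrin, 30 °C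
Reagents that add atoms: none
Why: Proposed new method: the catalytic aspartic acid of the cyclase should protonate C9 of the terminal alkene of 1 held in a chair-like fold, C5 of the C5=C6 alkene then attacks the tertiary C10 cation to make the C1'–C6' bond, and a base positioned by directed evolution next to C3' (C7 of 1) takes the proton that lies parallel to the empty orbital at C2', which leaves the C2'=C3' alkene. The closest known reaction type is the enantioselective monocyclisation of geranylacetone by engineered squalene–hopene cyclases that ends with loss of a methyl proton to the exocyclic gamma alkene, so only the site of the last deprotonation is without precedent. The ring closes in a 6-endo cation–olefin mode, both carbons of the attacking alkene ending up in the ring. The C1' stereocentre is set by the enzyme pocket, which fixes the fold of the chain and hence the face of C5 that bonds to C10, and the native fold of this enzyme family is expected to lead to (1S). The step needs proton loss at C3' in preference to the C2' methyl group and C1', and it must keep the ketone oxygen and water away from the C2' cation; the substrate helps in that it has only two alkenes, so that the cascade must stop after one ring, and its (5E) geometry fits the native chair fold, whereas the site of deprotonation depends on the evolved pocket alone.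

Step 2
Reactants: 2 4-[(1S)-2,6,6-trimethylcyclohex-2-en-1-yl]butan-2-one; 3 triethyl phosphonoacetate
Product: 4 ethyl (2E)-3-methyl-5-[(1S)-2,6,6-trimethylcyclohex-2-en-1-yl]pent-2-enoate
Conditions: NaH, THF, 0 °C → 50 °C; silica chromatography to remove the (2Z)-isomer
Reagents that add atoms: none
Why: Horner–Wadsworth–Emmons olefination of the methyl ketone with the stabilised phosphonate anion should favour the (E)-enoate through the reversibly formed oxaphosphetane, the minor (Z)-isomer is separable at the ester stage, and C1' lies three bonds from the carbonyl and cannot epimerise.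

Step 3
Reactants: 4 ethyl (2E)-3-methyl-5-[(1S)-2,6,6-trimethylcyclohex-2-en-1-yl]pent-2-enoate
Product: 5 (2E)-3-methyl-5-[(1S)-2,6,6-trimethylcyclohex-2-en-1-yl]pent-2-en-1-ol
Conditions: i-Bu2AlH (2.5 equiv), CH2Cl2, −78 °C → 0 °C; aq. KNaC4H4O6
Reagents that add atoms: none
Why: 1,2-reduction of the conjugated ester by the electrophilic aluminium hydride (i-Bu2AlH ester reduction) should give the allylic alcohol without touching either alkene or the stereocentre.

Step 4
Reactants: 5 (2E)-3-methyl-5-[(1S)-2,6,6-trimethylcyclohex-2-en-1-yl]pent-2-en-1-ol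
Product: 6 (2E)-1-bromo-3-methyl-5-[(1S)-2,6,6-trimethylcyclohex-2-en-1-yl]pent-2-ene
Conditions: PBr3 (0.4 equiv), pyridine (cat.), Et2O, −10 °C → 0 °C; used crude
Reagents that add atoms: phosphorus tribromide, BrP(Br)Br
Why: bromination of a primary allylic alcohol with PBr3 at low temperature proceeds by SN2 displacement of the phosphite ester and, as with farnesol, should keep the position and (E)-geometry of the alkene, the trace of pyridine buffering HBr away from the ring alkene.

Step 5
Reactants: 6 (2E)-1-bromo-3-methyl-5-[(1S)-2,6,6-trimethylcyclohex-2-en-1-yl]pent-2-ene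
Product: 7 {[(2E)-3-methyl-5-[(1S)-2,6,6-trimethylcyclohex-2-en-1-yl]pent-2-en-1-yl]sulfonyl}benzene
Conditions: PhSO2Na, DMF, 0 °C → rt
Reagents that add atoms: sodium benzenesulfinate, [Na+].[O-]S(=O)c1ccccc1
Why: S-alkylation of the sulfinate anion by SN2 at the primary allylic bromide (sulfinate alkylation) should give the allylic phenyl sulfone with the (E)-alkene unchanged.

Step 6
Reactants: 7 {[(2E)-3-methyl-5-[(1S)-2,6,6-trimethylcyclohex-2-en-1-yl]pent-2-en-1-yl]sulfonyl}benzene; 8 (2E)-4-chloro-3-methylbut-2-en-1-yl acetate
Product: 9 (2E,6E)-3,7-dimethyl-5-(phenylsulfonyl)-9-[(1S)-2,6,6-trimethylcyclohex-2-en-1-yl]nona-2,6-dien-1-yl acetate (mixture of C5 epimers)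
Conditions: KOt-Bu (1.1 equiv) added to 7 + 8, NaI (cat.), DMF, −20 °C
Reagents that add atoms: none
Why: Julia-type sulfone alkylation, in which the sulfone-stabilised allylic carbanion attacks the primary allylic chloride through its alpha carbon by SN2 faster than it adds to the acetate, should form C4–C5 with both (E)-alkenes intact; the new sulfone-bearing centre C5 forms without control, which does not matter because it becomes CH2 in step 7.

Step 7
Reactants: 9 (2E,6E)-3,7-dimethyl-5-(phenylsulfonyl)-9-[(1S)-2,6,6-trimethylcyclohex-2-en-1-yl]nona-2,6-dien-1-yl acetate (mixture of C5 epimers)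
Product: 11 (2E,6E)-3,7-dimethyl-9-[(1S)-2,6,6-trimethylcyclohex-2-en-1-yl]nona-2,6-dien-1-ol, via lithium alkoxide of the hydroxy sulfone 10 (not isolated)
Conditions: LiBHEt3 (5 equiv), THF, 0 °C, 30 min; then PdCl2(dppp) (5 mol %), 0 °C → rt
Reagents that add atoms: none
Why: LiBHEt3 should first cleave the acetate to the lithium alkoxide, after which zerovalent palladium formed in the flask ionises the allylic sulfone to a π-allyl complex that takes up hydride at the less substituted carbon that carried sulfur (palladium-catalysed hydride desulfonylation of allylic sulfones), so that the C6=C7 alkene keeps its position and (E)-geometry; the catalyst is added only after the ester is gone so that palladium meets no allylic C–O leaving group.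

Step 8
Reactants: 11 (2E,6E)-3,7-dimethyl-9-[(1S)-2,6,6-trimethylcyclohex-2-en-1-yl]nona-2,6-dien-1-ol; 12 linoleic acid
Product: 13 (2E,6E)-3,7-dimethyl-9-[(1S)-2,6,6-trimethylcyclohex-2-en-1-yl]nona-2,6-dien-1-yl (9Z,12Z)-octadeca-9,12-dienoate
Conditions: DCC, DMAP (cat.), CH2Cl2, 0 °C → rt, argon
Reagents that add atoms: none
Why: Steglich esterification, in which the O-acylisourea of the acid is passed on by DMAP as an acylpyridinium ion to the primary allylic alcohol, runs under neutral conditions that should leave the skipped (Z,Z)-diene, the four other alkenes and the stereocentre untouched.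

Compound list
1 | (5E)-6,10-dimethylundeca-5,9-dien-2-one ((E)-geranylacetone) | CC(C)=CCC/C(C)=C/CCC(C)=O | starting material
2 | 4-[(1S)-2,6,6-trimethylcyclohex-2-en-1-yl]butan-2-one ((S)-dihydro-alpha-ionone) | CC(=O)CC[C@@H]1C(C)=CCCC1(C)C | intermediate
3 | triethyl phosphonoacetate | CCOC(=O)CP(=O)(OCC)OCC | starting material
4 | ethyl (2E)-3-methyl-5-[(1S)-2,6,6-trimethylcyclohex-2-en-1-yl]pent-2-enoate | CCOC(=O)/C=C(\C)CC[C@@H]1C(C)=CCCC1(C)C | intermediate
5 | (2E)-3-methyl-5-[(1S)-2,6,6-trimethylcyclohex-2-en-1-yl]pent-2-en-1-ol | OC/C=C(\C)CC[C@@H]1C(C)=CCCC1(C)C | intermediate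
6 | (2E)-1-bromo-3-methyl-5-[(1S)-2,6,6-trimethylcyclohex-2-en-1-yl]pent-2-ene | BrC/C=C(\C)CC[C@@H]1C(C)=CCCC1(C)C | intermediate
7 | {[(2E)-3-methyl-5-[(1S)-2,6,6-trimethylcyclohex-2-en-1-yl]pent-2-en-1-yl]sulfonyl}benzene | O=S(=O)(C/C=C(\C)CC[C@@H]1C(C)=CCCC1(C)C)c1ccccc1 | intermediate
8 | (2E)-4-chloro-3-methylbut-2-en-1-yl acetate | CC(=O)OC/C=C(\C)CCl | starting material
9 | (2E,6E)-3,7-dimethyl-5-(phenylsulfonyl)-9-[(1S)-2,6,6-trimethylcyclohex-2-en-1-yl]nona-2,6-dien-1-yl acetate, C5 unassigned (both epimers) | CC(=O)OC/C=C(\C)CC(/C=C(\C)CC[C@@H]1C(C)=CCCC1(C)C)S(=O)(=O)c1ccccc1 | intermediate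
10 | lithium (2E,6E)-3,7-dimethyl-5-(phenylsulfonyl)-9-[(1S)-2,6,6-trimethylcyclohex-2-en-1-yl]nona-2,6-dien-1-olate, C5 unassigned (both epimers) | [Li+].[O-]C/C=C(\C)CC(/C=C(\C)CC[C@@H]1C(C)=CCCC1(C)C)S(=O)(=O)c1ccccc1 | intermediate (not isolated)
11 | (2E,6E)-3,7-dimethyl-9-[(1S)-2,6,6-trimethylcyclohex-2-en-1-yl]nona-2,6-dien-1-ol | OC/C=C(\C)CC/C=C(\C)CC[C@@H]1C(C)=CCCC1(C)C | intermediate
12 | linoleic acid ((9Z,12Z)-octadeca-9,12-dienoic acid) | CCCCC/C=C\C/C=C\CCCCCCCC(=O)O | starting material
13 | (2E,6E)-3,7-dimethyl-9-[(1S)-2,6,6-trimethylcyclohex-2-en-1-yl]nona-2,6-dien-1-yl (9Z,12Z)-octadeca-9,12-dienoate | CCCCC/C=C\C/C=C\CCCCCCCC(=O)OC/C=C(\C)CC/C=C(\C)CC[C@@H]1C(C)=CCCC1(C)C | target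

Total step count: 8. Longest linear sequence: 8 steps (1 → 13).

Steps most likely to fail

Step 1. Loss of a proton from the C2' methyl group, or capture of the C2' cation by the ketone oxygen, may outrun the wanted deprotonation at C3'. The fallback sets out from 1 and returns at 2, using known chemistry only. Compound 1 is cyclised with one of the existing gamma-selective cyclase variants to 4-[(1S)-2,2-dimethyl-6-methylidenecyclohexyl]butan-2-one F1. The exocyclic alkene of F1 is then moved into the ring with RhCl3·3H2O (cat.) in EtOH at 70 °C, a known exo-to-endo olefin isomerisation through a rhodium hydride. It should deliver the trisubstituted C2'=C3' alkene first, and it is stopped before the tetrasubstituted isomer, which would erase C1', begins to form. The product is 2.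

Step 7. Hydride may be delivered to the wrong end of the π-allyl unit, shifting the alkene to C5=C6, the (6E)-geometry may be lost, or the allylic C1–O bond may be hydrogenolysed if ester cleavage is incomplete when the catalyst is added. The fallback sets out from 6 and returns at 11 and avoids sulfur altogether. Bromide 6 alkylates the sodium enolate of ethyl acetoacetate (NaOEt, EtOH) to give ethyl (4E)-2-acetyl-5-methyl-7-[(1S)-2,6,6-trimethylcyclohex-2-en-1-yl]hept-4-enoate F2. Krapcho dealkoxycarbonylation (LiCl, wet DMSO, 150 °C) then gives (5E)-6-methyl-8-[(1S)-2,6,6-trimethylcyclohex-2-en-1-yl]oct-5-en-2-one F3. A second Horner–Wadsworth–Emmons olefination with 3 (NaH, THF), with removal of the (2Z)-isomer on silica, gives ethyl (2E,6E)-3,7-dimethyl-9-[(1S)-2,6,6-trimethylcyclohex-2-en-1-yl]nona-2,6-dienoate F4. Reduction with i-Bu2AlH gives 11.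

Step 2. Geometric selectivity in the olefination of a methyl ketone may be too low, and the (2Z)-isomer may co-elute. The fallback sets out from 2 and returns at 5. Kinetic enolisation on the methyl side (LDA, THF, −78 °C) and trapping with ClP(O)(OEt)2 gives diethyl 4-[(1S)-2,6,6-trimethylcyclohex-2-en-1-yl]but-1-en-2-yl phosphate F5. Elimination with excess LDA gives (6S)-6-(but-3-yn-1-yl)-1,5,5-trimethylcyclohex-1-ene F6. Negishi carboalumination (AlMe3, Cp2ZrCl2, CH2Cl2) adds methyl and aluminium syn across the alkyne, and the alkenylalane, activated with n-BuLi, is trapped with (CH2O)n to give 5 directly, with (E)-geometry fixed by the syn addition.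

Further compounds
F1 | step 1 | 4-[(1S)-2,2-dimethyl-6-methylidenecyclohexyl]butan-2-one ((S)-gamma-dihydroionone) | CC(=O)CC[C@@H]1C(=C)CCCC1(C)C
F2 | step 7 | ethyl (4E)-2-acetyl-5-methyl-7-[(1S)-2,6,6-trimethylcyclohex-2-en-1-yl]hept-4-enoate (both C2 epimers) | CCOC(=O)C(C/C=C(\C)CC[C@@H]1C(C)=CCCC1(C)C)C(C)=O
F3 | step 7 | (5E)-6-methyl-8-[(1S)-2,6,6-trimethylcyclohex-2-en-1-yl]oct-5-en-2-one | CC(=O)CC/C=C(\C)CC[C@@H]1C(C)=CCCC1(C)C
F4 | step 7 | ethyl (2E,6E)-3,7-dimethyl-9-[(1S)-2,6,6-trimethylcyclohex-2-en-1-yl]nona-2,6-dienoate | CCOC(=O)/C=C(\C)CC/C=C(\C)CC[C@@H]1C(C)=CCCC1(C)C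
F5 | step 2 | diethyl 4-[(1S)-2,6,6-trimethylcyclohex-2-en-1-yl]but-1-en-2-yl phosphate | C=C(CC[C@@H]1C(C)=CCCC1(C)C)OP(=O)(OCC)OCC
F6 | step 2 | (6S)-6-(but-3-yn-1-yl)-1,5,5-trimethylcyclohex-1-ene | C#CCC[C@@H]1C(C)=CCCC1(C)C
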